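All runs are calculated for substances that don't exist; scatter was added.

Count the target against the reagent that the second substrate leaves over.

- Friday's: solid substrate 0.40 M; reagent 0.44 M; second substrate 0.40 M; the very flask that is asked about, followed so far
- flask: solid substrate 0.40 M; reagent 0.440 M; second substrate 0.400 M; time 1.0 h

Friday's run (percent of the solid substrate charged)

| time / min | solid substrate / % | target / % |
|---|---|---|
| 2.50 | 54.7 | 2.4 |
| 5.00 | 36.8 | 2.5 |
| 8.00 | 28.6 | 3.3 |
| 15.0 | 27.0 | 3.8 |
| 30.0 | 26.9 | 3.0 |

(readings scatter by 0.5 percentage points)

- given per volume of solution although it is solid: solid substrate
- at the start none of the solid substrate is in solution
- what has only dissolved of solid substrate counts as not reacted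
- the reaction counts as stopped when no species that holds the solid substrate changes by six tenths of a point or more over the second half of the time
- starting material means what is dissolved; the solid is not counted in it

- which holds at 1.0 h: what has brought the reaction to rest, or that it has not come to rest (for what has run out or reacted, a solid counts together with what of it has only dissolved) (the reagent has run out first / it is still moving / forward and back rates have come level / all of the solid substrate has reacted)
- part of the solid substrate that has turned into other species by 1.0 h (what has only dissolved does not count)
- target at 1.0 h, in percent of the solid substrate charged
- starting material at 1.0 h, in percent of the solid substrate charged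
- amount of target if the flask were left three thousand times as long, in percent of the solid substrate charged

Friday's flask is the asked flask, followed so far. Its solid moves by 0.1 percentage points between the last two readings, less than the scatter, so I take those two readings as the flask at rest. Over them the target averages 3.40 % of the charge, and what neither solid nor target holds, the starting material, is 69.6 %. The target is far less than that, so I reckon it as a small correction on the dissolved pool. I assume that each second substrate takes one reagent, which leaves 10.0 % of the solid charge as spare reagent, less what the target holds. Target over starting material times free reagent, each as a fraction of the solid charge, then reads 0.740; call this the holding number, an equilibrium constant in units of the charge. It is a reading and carries the scatter.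

The forecast, a little apart from my figures, says forward and back rates have come level, with conversion 3.5 %, target 3.3 %, starting material 69.5 % and long-wait target 3.4 %: “a fast, unfavourable equilibrium held at constant dissolved concentration, with solid still present”.

The flask gives forward and back rates have come level, with conversion 3.47 %, target 3.47 %, starting material 70.0 % and long-wait target 0 %.

    starting material + reagent ⇌ target (K = 2.00 M⁻¹, k = 1.00 M⁻¹ s⁻¹)
    second substrate + reagent → second product (k = 1.40 M⁻¹ s⁻¹)
    reagent → decomposition product (k = 1.40 × 10⁻⁵ s⁻¹)
    solid substrate ⇌ starting material, rate k4*(cs4 - [starting material]) while solid is left; crystals form when [starting material] > cs4 (solubility = 0.280 M, k = 0.00680 s⁻¹)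

Keep the holding number, 0.740. By decomposition alone the reagent has a half-life of 14 h. After 10.0 h this flask has 4.21 % of its own reagent charge, which is 4.63 % of the solid charge; multiplied by 70.0 % starting material, the holding number gives 2.40 % target, and the flask holds 2.60 %. The neighbour charged with 1.8 M of reagent has 0 % solid at the end, and its charge less the second substrate's share is 3.50 times the solid charge. Solving the holding number for target, with starting material as the rest of the charge, gives 67.6 %; that neighbour holds 68.2 %.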